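**Strategy.** The route rests on building ring A last. Its bonds C4a–C8a, C5–C6 and C7–C8 are disconnected so that the benzene ring and the O1–C2–C3–O4 dioxane ring appear together. The feature exploited is that ring A is a benzene with two adjacent oxygens, O1 and O4, which both sit on the stereodefined C2–C3 unit. Each oxygen can carry an alkynyl ether, and C6/C7 can come from an (E)-aryl enyne. One cationic rhodium-catalysed [2+2+2] cycloaddition should then close two rings and form three C–C bonds without touching C2 or C3. The precursor is the bis(alkynyl ether) of the (1R,2R)-diaryl diol, with the O1 alkyne capped by triethylsilyl to steer the enyne.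

Key step: step 9

**Remarks on the chemistry**
- Numbering: benzodioxane O1, C2, C3, O4, C4a, C5–C8, C8a. The 3,4-dioxygenated (catechol) aryl is on C2, the 3,5-dioxygenated (resorcinol) aryl on C3, and the stilbene arm on C6 (para to C8a–O1). Bn = benzyl; PPTS = pyridinium 4-toluenesulfonate.
- Stereochemical check: C2 and C3 are both R in the target. The substituent priorities (O > neighbouring carbinol C > aryl > H) are the same in the diol derivatives, the cyclisation precursor and its product, so all are (R,R), and the threo diol maps onto the trans ring.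
- Assumption: the camphor-derived oxaziridine is taken to show the same facial sense with this substituted deoxybenzoin enolate as with the parent one, where the (+)-reagent gives the S ketol. If the sense were reversed, the antipodal reagent would be used.
- Design points. Which oxygen carries which alkyne fixes the regiochemistry of ring A, so the O4 hydroxyl is masked as an acetal that cannot migrate under KH (a silyl ether could). It is unmasked while the O1 substituent is still the robust dichlorovinyl ether, so no deprotection is ever run next to an alkynyl ether. The steering silyl group is triethylsilyl, which should survive the alkoxide and organolithium steps that follow its introduction and still leave C8 under mild acid.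

Step 1
Reactants: 1 1-[3,4-bis(benzyloxy)phenyl]ethanone; 2 1-bromo-3,5-bis(benzyloxy)benzene
Product: 3 1-[3,4-bis(benzyloxy)phenyl]-2-[3,5-bis(benzyloxy)phenyl]ethanone
Conditions: Pd(OAc)2 (2 mol %), Xantphos (2.4 mol %), NaOtBu (2.2 equiv), THF, 70 °C
Reagents that add atoms: none
Why: Palladium-catalysed α-arylation of the ketone enolate (oxidative addition of 2 to zerovalent palladium, enolate transfer, reductive elimination) is well established for acetophenones and aryl bromides, and the more acidic product is held as its enolate, which suppresses diarylation.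

Step 2
Reactants: 3 1-[3,4-bis(benzyloxy)phenyl]-2-[3,5-bis(benzyloxy)phenyl]ethanone
Product: 4 (2R)-1-[3,4-bis(benzyloxy)phenyl]-2-[3,5-bis(benzyloxy)phenyl]-2-hydroxyethan-1-one
Conditions: NaN(SiMe3)2 (1.2 equiv), THF, −78 °C; (−)-(2S,8aR)-(camphorsulfonyl)oxaziridine (1.5 equiv), −78 °C; AcOH, −78 °C
Reagents that add atoms: (−)-(2S,8aR)-(camphorsulfonyl)oxaziridine, CC1(C)[C@H]2CC[C@@]13CS(=O)(=O)N4O[C@]34C2
Why: Davis oxidation, in which the (Z)-sodium enolate attacks the oxaziridine oxygen in an SN2-type transition state and the camphor framework shields one enolate face, so the new C3 stereocentre should form as R under reagent control, with the benzyl ethers inert to the amide base at −78 °C.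

Step 3
Reactants: 4 (2R)-1-[3,4-bis(benzyloxy)phenyl]-2-[3,5-bis(benzyloxy)phenyl]-2-hydroxyethan-1-one
Product: 6 (1R,2R)-1-[3,4-bis(benzyloxy)phenyl]-2-[3,5-bis(benzyloxy)phenyl]-2-[(2-methoxypropan-2-yl)oxy]ethan-1-ol, via acetal-protected ketone 5 (not isolated)
Conditions: 2-methoxypropene (3 equiv), PPTS (5 mol %), CH2Cl2, 0 °C; Et3N, evaporate; KBH(s-Bu)3 (1.5 equiv), THF, −78 °C; H2O
Reagents that add atoms: 2-methoxypropene, C=C(C)OC
Why: Acid-catalysed addition of the hydroxyl to 2-methoxypropene gives a base-stable acetal that cannot migrate between the two oxygens later, and the bulky, non-chelating potassium borohydride then reduces the aryl ketone under polar Felkin–Anh control (hydride anti to the C3–O bond and past the C3 hydrogen), which should set C2 as R and give the threo (1R,2R) alcohol.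

Step 4
Reactants: 6 (1R,2R)-1-[3,4-bis(benzyloxy)phenyl]-2-[3,5-bis(benzyloxy)phenyl]-2-[(2-methoxypropan-2-yl)oxy]ethan-1-ol
Product: 8 (1R,2R)-2-[3,4-bis(benzyloxy)phenyl]-1-[3,5-bis(benzyloxy)phenyl]-2-{[(E)-1,2-dichloroethenyl]oxy}ethan-1-ol, via dichlorovinyl ether acetal 7 (not isolated)
Conditions: KH (2.2 equiv), THF, 0 °C to rt; Cl2C=CHCl (1.3 equiv), rt; aqueous work-up; PPTS (10 mol %), MeOH, 0 °C to rt
Reagents that add atoms: trichloroethylene, ClC=C(Cl)Cl
Why: Alkoxide addition to dichloroacetylene formed in situ from trichloroethylene (the standard dichlorovinyl ether entry to alkynyl ethers) puts the two-carbon unit on O1 by anti addition to give the E ether, and the very acid-labile acetal on O4 is then exchanged off by mild transacetalisation in methanol while the dichlorovinyl ether and both stereocentres stay untouched.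

Step 5
Reactants: 8 (1R,2R)-2-[3,4-bis(benzyloxy)phenyl]-1-[3,5-bis(benzyloxy)phenyl]-2-{[(E)-1,2-dichloroethenyl]oxy}ethan-1-ol
Product: 9 (1R,2R)-2-[3,4-bis(benzyloxy)phenyl]-1-[3,5-bis(benzyloxy)phenyl]-2-{[(triethylsilyl)ethynyl]oxy}ethan-1-ol
Conditions: n-BuLi (3.3 equiv), THF, −78 to −40 °C; Et3SiCl (1.05 equiv), −78 °C; H2O
Reagents that add atoms: chlorotriethylsilane, CC[Si](Cl)(CC)CC
Why: Dehydrochlorination to the chloroalkynyl ether and chlorine–lithium exchange give the lithium alkoxyacetylide beside the O4 lithium alkoxide, and at −78 °C the unhindered acetylide carbon should be silylated by one equivalent of Et3SiCl much faster than the aggregated, hindered secondary alkoxide (acetylide C-silylation).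

Step 6
Reactants: 9 (1R,2R)-2-[3,4-bis(benzyloxy)phenyl]-1-[3,5-bis(benzyloxy)phenyl]-2-{[(triethylsilyl)ethynyl]oxy}ethan-1-ol
Product: 11 (1R,2R)-1-[3,4-bis(benzyloxy)phenyl]-2-[3,5-bis(benzyloxy)phenyl]-2-(ethynyloxy)-1-{[(triethylsilyl)ethynyl]oxy}ethane, via dichlorovinyl ether 10 (not isolated)
Conditions: KH (2.2 equiv), THF, 0 °C; Cl2C=CHCl (1.3 equiv), 0 °C to rt; then −78 °C, n-BuLi (2.5 equiv), −78 to −40 °C; MeOH, −78 °C; cold work-up, Et3N-deactivated silica, use at once
Reagents that add atoms: trichloroethylene, ClC=C(Cl)Cl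
Why: The same trichloroethylene sequence run in one pot (alkoxide addition to dichloroacetylene, then n-BuLi elimination with chlorine–lithium exchange and protonation of the acetylide) installs the terminal ethynyl ether on O4, the C–SiEt3 bond being inert to n-BuLi at −78 °C and far slower than a C–SiMe3 bond toward attack by the alkoxide.

Step 7
Reactants: 12 3,5-bis(benzyloxy)benzaldehyde
Product: 13 1,3-bis(benzyloxy)-5-[(E)-2-iodoethenyl]benzene
Conditions: CrCl2 (6 equiv), CHI3 (2 equiv), THF, 0 °C to rt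
Reagents that add atoms: iodoform, IC(I)I
Why: Takai olefination, in which the geminal dichromium species generated from CHI3 and divalent chromium adds to the aldehyde and eliminates to the vinyl iodide, with an E preference that is reliable for aromatic aldehydes.

Step 8
Reactants: 13 1,3-bis(benzyloxy)-5-[(E)-2-iodoethenyl]benzene
Product: 15 (E)-1-[3,5-bis(benzyloxy)phenyl]but-1-en-3-yne, via trimethylsilyl enyne 14 (not isolated)
Conditions: HC≡CSiMe3 (1.5 equiv), Pd(PPh3)2Cl2 (2 mol %), CuI (4 mol %), Et3N, THF, rt; silica plug; K2CO3 (0.2 equiv), MeOH, rt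
Reagents that add atoms: ethynyltrimethylsilane, C#C[Si](C)(C)C
Why: Sonogashira coupling of the vinyl iodide proceeds with retention of the E geometry, and carbonate-catalysed methanolysis then cleaves the C(sp)–SiMe3 bond to the terminal enyne without touching the benzyl ethers.

Step 9
Reactants: 11 (1R,2R)-1-[3,4-bis(benzyloxy)phenyl]-2-[3,5-bis(benzyloxy)phenyl]-2-(ethynyloxy)-1-{[(triethylsilyl)ethynyl]oxy}ethane; 15 (E)-1-[3,5-bis(benzyloxy)phenyl]but-1-en-3-yne
Product: 16 (2R,3R)-2-[3,4-bis(benzyloxy)phenyl]-3-[3,5-bis(benzyloxy)phenyl]-6-{(E)-2-[3,5-bis(benzyloxy)phenyl]ethenyl}-8-(triethylsilyl)-2,3-dihydro-1,4-benzodioxine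
Conditions: [Rh(cod)2]BF4 (10 mol %), rac-BINAP (10 mol %), CH2Cl2, H2 (1 atm) then Ar; 11 + 15 (2.5 equiv) in CH2Cl2 added over 2 h, rt
Reagents that add atoms: none
Why: Proposed new method: the two alkynyl ether units of 11 bind the cationic monovalent rhodium centre and couple oxidatively at their oxygen-bearing carbons (C4a–C8a) to a trivalent rhodacyclopentadiene, the enyne triple bond then inserts, and reductive elimination completes C5–C6 and C7–C8 and releases the arene and the catalyst. The closest known reaction type is the cationic rhodium/bisphosphine [2+2+2] cycloaddition of tethered diynes with terminal alkynes, together with the known participation of alkynyl ethers in such cyclotrimerisations; what is new is a diyne whose tether is a 1,2-diol carrying two ynol ethers. The dioxane closes in the oxidative-coupling step as the six-membered ring fused to the metallacycle (the anti aryl groups hold O1 and O4 gauche, which preorganises the two alkynes), and ring A closes by the insertion/reductive-elimination pair as a formal [2+2+2] cycloaddition. No stereocentre is formed and the C2–O1 and C3–O4 bonds are never broken, so the (2R,3R) configuration is carried through unchanged. Regiochemistry is secured by the Et3Si group on C8, which makes bonding of C8 to a substituted carbon prohibitive, so the enyne CH should bond to C8 and its alkenyl-bearing carbon to the unhindered C5–H terminus; the triple bond is preferred over the styrenyl double bond because alkynes coordinate and insert much faster, and slow addition at room temperature limits enyne homo-trimerisation and thermal loss of the ynol ethers.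

Step 10
Reactants: 16 (2R,3R)-2-[3,4-bis(benzyloxy)phenyl]-3-[3,5-bis(benzyloxy)phenyl]-6-{(E)-2-[3,5-bis(benzyloxy)phenyl]ethenyl}-8-(triethylsilyl)-2,3-dihydro-1,4-benzodioxine
Product: 17 (2R,3R)-2-[3,4-bis(benzyloxy)phenyl]-3-[3,5-bis(benzyloxy)phenyl]-6-{(E)-2-[3,5-bis(benzyloxy)phenyl]ethenyl}-2,3-dihydro-1,4-benzodioxine
Conditions: CF3CO2H (10 equiv), CH2Cl2, 0 °C
Reagents that add atoms: none
Why: Ipso-protodesilylation (electrophilic aromatic substitution), in which protonation at C8 is favoured by the ortho oxygen O1 and by the β-silicon effect, so the C–Si bond should be cleaved by brief cold acid that leaves the benzyl ethers, the E-alkene and the dioxane stereocentres alone.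

Step 11
Reactants: 17 (2R,3R)-2-[3,4-bis(benzyloxy)phenyl]-3-[3,5-bis(benzyloxy)phenyl]-6-{(E)-2-[3,5-bis(benzyloxy)phenyl]ethenyl}-2,3-dihydro-1,4-benzodioxine
Product: 18 maackin, 4-[(2R,3R)-3-(3,5-dihydroxyphenyl)-6-[(E)-2-(3,5-dihydroxyphenyl)ethenyl]-2,3-dihydro-1,4-benzodioxin-2-yl]benzene-1,2-diol
Conditions: BCl3 (12 equiv), C6HMe5 (18 equiv), CH2Cl2, −78 °C; MeOH, −78 °C to rt
Reagents that add atoms: none
Why: Lewis-acid debenzylation in which BCl3 activates the six primary benzyl aryl ethers at −78 °C and pentamethylbenzene, a non-Lewis-basic cation scavenger, takes up the benzyl cations by Friedel–Crafts alkylation, conditions that do not reduce the stilbene double bond and should spare the hindered secondary C2–O1 and C3–O4 bonds because the para-oxygen donor of the C2 aryl group is tied up as a borate early.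

**Compound list**
1 | 1-[3,4-bis(benzyloxy)phenyl]ethanone | CC(=O)c1ccc(OCc2ccccc2)c(OCc2ccccc2)c1 | starting material
2 | 1-bromo-3,5-bis(benzyloxy)benzene | Brc1cc(OCc2ccccc2)cc(OCc2ccccc2)c1 | starting material
3 | 1-[3,4-bis(benzyloxy)phenyl]-2-[3,5-bis(benzyloxy)phenyl]ethanone | O=C(Cc1cc(OCc2ccccc2)cc(OCc2ccccc2)c1)c1ccc(OCc2ccccc2)c(OCc2ccccc2)c1 | intermediate
4 | (2R)-1-[3,4-bis(benzyloxy)phenyl]-2-[3,5-bis(benzyloxy)phenyl]-2-hydroxyethan-1-one | O[C@H](c1cc(OCc2ccccc2)cc(OCc2ccccc2)c1)C(=O)c1ccc(OCc2ccccc2)c(OCc2ccccc2)c1 | intermediate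
5 | (2R)-1-[3,4-bis(benzyloxy)phenyl]-2-[3,5-bis(benzyloxy)phenyl]-2-[(2-methoxypropan-2-yl)oxy]ethan-1-one (not isolated) | COC(C)(C)O[C@H](c1cc(OCc2ccccc2)cc(OCc2ccccc2)c1)C(=O)c1ccc(OCc2ccccc2)c(OCc2ccccc2)c1 | intermediate
6 | (1R,2R)-1-[3,4-bis(benzyloxy)phenyl]-2-[3,5-bis(benzyloxy)phenyl]-2-[(2-methoxypropan-2-yl)oxy]ethan-1-ol | COC(C)(C)O[C@H](c1cc(OCc2ccccc2)cc(OCc2ccccc2)c1)[C@@H](c1ccc(OCc2ccccc2)c(OCc2ccccc2)c1)O | intermediate
7 | (1R,2R)-1-[3,4-bis(benzyloxy)phenyl]-2-[3,5-bis(benzyloxy)phenyl]-1-{[(E)-1,2-dichloroethenyl]oxy}-2-[(2-methoxypropan-2-yl)oxy]ethane (not isolated) | COC(C)(C)O[C@H](c1cc(OCc2ccccc2)cc(OCc2ccccc2)c1)[C@@H](c1ccc(OCc2ccccc2)c(OCc2ccccc2)c1)O/C(Cl)=C\Cl | intermediate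
8 | (1R,2R)-2-[3,4-bis(benzyloxy)phenyl]-1-[3,5-bis(benzyloxy)phenyl]-2-{[(E)-1,2-dichloroethenyl]oxy}ethan-1-ol | O[C@H](c1cc(OCc2ccccc2)cc(OCc2ccccc2)c1)[C@@H](c1ccc(OCc2ccccc2)c(OCc2ccccc2)c1)O/C(Cl)=C\Cl | intermediate
9 | (1R,2R)-2-[3,4-bis(benzyloxy)phenyl]-1-[3,5-bis(benzyloxy)phenyl]-2-{[(triethylsilyl)ethynyl]oxy}ethan-1-ol | O[C@H](c1cc(OCc2ccccc2)cc(OCc2ccccc2)c1)[C@@H](c1ccc(OCc2ccccc2)c(OCc2ccccc2)c1)OC#C[Si](CC)(CC)CC | intermediate
10 | (1R,2R)-1-[3,4-bis(benzyloxy)phenyl]-2-[3,5-bis(benzyloxy)phenyl]-2-{[(E)-1,2-dichloroethenyl]oxy}-1-{[(triethylsilyl)ethynyl]oxy}ethane (not isolated) | Cl/C=C(Cl)\O[C@H](c1cc(OCc2ccccc2)cc(OCc2ccccc2)c1)[C@@H](c1ccc(OCc2ccccc2)c(OCc2ccccc2)c1)OC#C[Si](CC)(CC)CC | intermediate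
11 | (1R,2R)-1-[3,4-bis(benzyloxy)phenyl]-2-[3,5-bis(benzyloxy)phenyl]-2-(ethynyloxy)-1-{[(triethylsilyl)ethynyl]oxy}ethane | C#CO[C@H](c1cc(OCc2ccccc2)cc(OCc2ccccc2)c1)[C@@H](c1ccc(OCc2ccccc2)c(OCc2ccccc2)c1)OC#C[Si](CC)(CC)CC | intermediate
12 | 3,5-bis(benzyloxy)benzaldehyde | O=Cc1cc(OCc2ccccc2)cc(OCc2ccccc2)c1 | starting material
13 | 1,3-bis(benzyloxy)-5-[(E)-2-iodoethenyl]benzene | I/C=C/c1cc(OCc2ccccc2)cc(OCc2ccccc2)c1 | intermediate
14 | {(E)-4-[3,5-bis(benzyloxy)phenyl]but-3-en-1-yn-1-yl}trimethylsilane (not isolated) | C[Si](C)(C)C#C/C=C/c1cc(OCc2ccccc2)cc(OCc2ccccc2)c1 | intermediate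
15 | (E)-1-[3,5-bis(benzyloxy)phenyl]but-1-en-3-yne | C#C/C=C/c1cc(OCc2ccccc2)cc(OCc2ccccc2)c1 | intermediate
16 | (2R,3R)-2-[3,4-bis(benzyloxy)phenyl]-3-[3,5-bis(benzyloxy)phenyl]-6-{(E)-2-[3,5-bis(benzyloxy)phenyl]ethenyl}-8-(triethylsilyl)-2,3-dihydro-1,4-benzodioxine | c1ccccc1COc1cc(OCc2ccccc2)cc(/C=C/c2cc([Si](CC)(CC)CC)c3c(c2)O[C@H](c2cc(OCc4ccccc4)cc(OCc4ccccc4)c2)[C@@H](c2ccc(OCc4ccccc4)c(OCc4ccccc4)c2)O3)c1 | intermediate
17 | (2R,3R)-2-[3,4-bis(benzyloxy)phenyl]-3-[3,5-bis(benzyloxy)phenyl]-6-{(E)-2-[3,5-bis(benzyloxy)phenyl]ethenyl}-2,3-dihydro-1,4-benzodioxine | c1ccccc1COc1cc(OCc2ccccc2)cc(/C=C/c2ccc3c(c2)O[C@H](c2cc(OCc4ccccc4)cc(OCc4ccccc4)c2)[C@@H](c2ccc(OCc4ccccc4)c(OCc4ccccc4)c2)O3)c1 | intermediate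
18 | maackin, 4-[(2R,3R)-3-(3,5-dihydroxyphenyl)-6-[(E)-2-(3,5-dihydroxyphenyl)ethenyl]-2,3-dihydro-1,4-benzodioxin-2-yl]benzene-1,2-diol | Oc1cc(O)cc(/C=C/c2ccc3c(c2)O[C@H](c2cc(O)cc(O)c2)[C@@H](c2ccc(O)c(O)c2)O3)c1 | target

**Step count.** Total: 11 steps. Longest linear sequence: 9 steps (steps 1–6, then 9–11); steps 7–8 make the enyne in a separate branch.

**Steps most likely to fail**

1. Step 9. What may go wrong: the enyne may homo-trimerise or the diyne may couple with itself faster than the cross reaction; the insertion may not be fully regioselective; the ynol ethers may decompose at the Lewis-acidic cationic metal. The fallback uses known chemistry only, sets out from 6 and returns at 17. The potassium alkoxide of 6 (KN(SiMe3)2, THF/DMF, 0 °C) displaces fluoride from 3-bromo-4-fluorobenzaldehyde by nucleophilic aromatic substitution, giving the MOP-protected bromoaryl ether F1 with O1 para to the formyl group. Mild hydrolysis of the acetal (AcOH–THF–H2O, rt) gives the bromoaryl ether alcohol F2. Intramolecular palladium-catalysed C–O coupling (Pd(OAc)2, 2-(di-tert-butylphosphino)-1,1′-binaphthyl, Cs2CO3, toluene, 70 °C) closes the dioxane without breaking either stereogenic C–O bond and gives the benzodioxine-6-carbaldehyde F3. Horner–Wadsworth–Emmons olefination (NaH, THF, 0 °C to rt) with diethyl [3,5-bis(benzyloxy)benzyl]phosphonate F4, made by Michaelis–Arbuzov reaction of commercial 3,5-bis(benzyloxy)benzyl bromide with P(OEt)3, should give the E-stilbene 17, which rejoins the route at step 11.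

2. Step 6. What may go wrong: the potassium alkoxide on O4 may attack the neighbouring silylalkynyl ether (silyl transfer or 5-exo addition to the triple bond) before it is trapped by dichloroacetylene, and the terminal ethynyl ether may be lost on isolation through heat or trace acid. The fallback avoids any alkoxide, sets out from 9 and returns at 11. Neutral formylation with N-formylbenzotriazole (THF, rt) gives the formate ester F5. Ramirez-type dibromo-olefination (CBr4, PPh3, CH2Cl2, 0 °C) converts it into the 2,2-dibromovinyl ether F6. n-BuLi (2.2 equiv, THF, −78 °C) then effects bromine–lithium exchange, Fritsch–Buttenberg–Wiechell-type rearrangement and deprotonation to the lithium acetylide, and a cold water quench gives 11.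

3. Step 3. What may go wrong: facial selectivity of the hydride reduction may be poor if the C3 aryl group, and not the C3–O bond, takes the position anti to the incoming hydride, which would give the erythro alcohol. The fallback uses the best-precedented Felkin–Anh director, sets out from 4 and returns at 8. Silylation (i-Pr3SiOTf, 2,6-lutidine, CH2Cl2, −78 °C) gives the triisopropylsilyl-protected ketone F7. Reduction with LiBH(s-Bu)3 (THF, −78 °C) gives the threo silyl ether alcohol F8. KH is then added to F8 premixed with Cl2C=CHCl in THF at 0 °C, so that the alkoxide is trapped before the bulky silyl group can migrate, giving the silyl dichlorovinyl ether F9. Bu4NF (THF, 0 °C) frees O4–H to give 8. The migration risk is why this is not the main route.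

**Further compounds**
F1 | step 9 | 3-bromo-4-{(1R,2R)-1-[3,4-bis(benzyloxy)phenyl]-2-[3,5-bis(benzyloxy)phenyl]-2-[(2-methoxypropan-2-yl)oxy]ethoxy}benzaldehyde | COC(C)(C)O[C@H](c1cc(OCc2ccccc2)cc(OCc2ccccc2)c1)[C@@H](c1ccc(OCc2ccccc2)c(OCc2ccccc2)c1)Oc1ccc(C=O)cc1Br
F2 | step 9 | 3-bromo-4-{(1R,2R)-1-[3,4-bis(benzyloxy)phenyl]-2-[3,5-bis(benzyloxy)phenyl]-2-hydroxyethoxy}benzaldehyde | O[C@H](c1cc(OCc2ccccc2)cc(OCc2ccccc2)c1)[C@@H](c1ccc(OCc2ccccc2)c(OCc2ccccc2)c1)Oc1ccc(C=O)cc1Br
F3 | step 9 | (2R,3R)-2-[3,4-bis(benzyloxy)phenyl]-3-[3,5-bis(benzyloxy)phenyl]-2,3-dihydro-1,4-benzodioxine-6-carbaldehyde | O=Cc1ccc2c(c1)O[C@H](c1cc(OCc3ccccc3)cc(OCc3ccccc3)c1)[C@@H](c1ccc(OCc3ccccc3)c(OCc3ccccc3)c1)O2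
F4 | step 9 | diethyl [3,5-bis(benzyloxy)benzyl]phosphonate | CCOP(=O)(Cc1cc(OCc2ccccc2)cc(OCc2ccccc2)c1)OCC
F5 | step 6 | (1R,2R)-2-[3,4-bis(benzyloxy)phenyl]-1-[3,5-bis(benzyloxy)phenyl]-2-{[(triethylsilyl)ethynyl]oxy}ethyl formate | O=CO[C@H](c1cc(OCc2ccccc2)cc(OCc2ccccc2)c1)[C@@H](c1ccc(OCc2ccccc2)c(OCc2ccccc2)c1)OC#C[Si](CC)(CC)CC
F6 | step 6 | (1R,2R)-1-[3,4-bis(benzyloxy)phenyl]-2-[3,5-bis(benzyloxy)phenyl]-2-[(2,2-dibromoethenyl)oxy]-1-{[(triethylsilyl)ethynyl]oxy}ethane | BrC(Br)=CO[C@H](c1cc(OCc2ccccc2)cc(OCc2ccccc2)c1)[C@@H](c1ccc(OCc2ccccc2)c(OCc2ccccc2)c1)OC#C[Si](CC)(CC)CC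
F7 | step 3 | (2R)-1-[3,4-bis(benzyloxy)phenyl]-2-[3,5-bis(benzyloxy)phenyl]-2-{[tri(propan-2-yl)silyl]oxy}ethan-1-one | CC(C)[Si](C(C)C)(C(C)C)O[C@H](c1cc(OCc2ccccc2)cc(OCc2ccccc2)c1)C(=O)c1ccc(OCc2ccccc2)c(OCc2ccccc2)c1
F8 | step 3 | (1R,2R)-1-[3,4-bis(benzyloxy)phenyl]-2-[3,5-bis(benzyloxy)phenyl]-2-{[tri(propan-2-yl)silyl]oxy}ethan-1-ol | CC(C)[Si](C(C)C)(C(C)C)O[C@H](c1cc(OCc2ccccc2)cc(OCc2ccccc2)c1)[C@@H](c1ccc(OCc2ccccc2)c(OCc2ccccc2)c1)O
F9 | step 3 | (1R,2R)-1-[3,4-bis(benzyloxy)phenyl]-2-[3,5-bis(benzyloxy)phenyl]-1-{[(E)-1,2-dichloroethenyl]oxy}-2-{[tri(propan-2-yl)silyl]oxy}ethane | CC(C)[Si](C(C)C)(C(C)C)O[C@H](c1cc(OCc2ccccc2)cc(OCc2ccccc2)c1)[C@@H](c1ccc(OCc2ccccc2)c(OCc2ccccc2)c1)O/C(Cl)=C\Cl
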